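The cyclobutane (C1, C6, C7, C8) is disconnected at C6–C7, the bond between the methyl-bearing ring-fusion carbon C6 and the CH(CH3) carbon C7. Placing NH between these two atoms gives a cis-fused hexahydroindole, in which the four contiguous stereocentres that become C7, C8, C1 and C6 are set by chelate-controlled enolate alkylations and a face-selective annulation. Nitrogen deletion then forges C6–C7 with retention and closes the four-membered ring of the bicyclo[4.2.0]octene in one operation. The substrate of that step is the free secondary amine bearing the C3 methyl ester and a silyl-protected C4 carbinol; enone, diene, pyranone and endoperoxide follow.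

Key step: step 10

Remark on the chemistry: target, amine and cyclobutane are mutually consistent in connectivity and configuration (C1, C6, C7, C8 of the target = C3a, C7a, C2, C3 of the indole), so no structure needed correction. A free NH 4-oxohexahydroindole, however, is a Mannich base that can expel the amine and aromatise to a 3,5-dimethylphenol, and its ketone is exposed to the trivalent iodine oxidant. The contraction is therefore run on the 4-O-silyl carbinol 14 (carbinol configuration immaterial, drawn as the expected 4R epimer), and the 2-oxobicyclooctene 17 is released one step later.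

Step 1
Reactants: 1 methyl (3S)-3-[(tert-butoxycarbonyl)amino]butanoate; 2 3-bromo-2-methylprop-1-ene
Product: 3 methyl (2S,3S)-3-[(tert-butoxycarbonyl)amino]-2-(2-methylprop-2-en-1-yl)butanoate
Conditions: LiN(iPr)2 (2.2 equiv), THF, −78 °C; then 2, −78 → −40 °C; aq NH4Cl
Reagents that add atoms: none
Why: Enolate alkylation of the N,C-dilithiated β-amino ester, in which lithium chelation between carbamate nitrogen and ester enolate fixes the enolate and the allylic bromide enters anti to the C3 methyl group, giving the anti (2S,3S) product.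

Step 2
Reactants: 3 methyl (2S,3S)-3-[(tert-butoxycarbonyl)amino]-2-(2-methylprop-2-en-1-yl)butanoate
Product: 4 methyl (2R,3S)-3-[(tert-butoxycarbonyl)amino]-2-methyl-2-(2-methylprop-2-en-1-yl)butanoate
Conditions: LiN(iPr)2 (2.3 equiv), THF/DMPU, −78 → −30 °C; MeI, −78 → 0 °C; aq NH4Cl
Reagents that add atoms: iodomethane, CI
Why: A second enolate alkylation through the same chelate, in which iodomethane again enters anti to the C3 methyl group, so that the order methallyl then methyl defines the quaternary centre as 2R (1,2-induction).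

Step 3
Reactants: 4 methyl (2R,3S)-3-[(tert-butoxycarbonyl)amino]-2-methyl-2-(2-methylprop-2-en-1-yl)butanoate
Product: 7 methyl (2S,3R)-2,3,5-trimethyl-3,4-dihydro-2H-pyrrole-3-carboxylate, via keto carbamate 5 (not isolated), via amino ketone 6 (not isolated)
Conditions: O3, CH2Cl2/MeOH, −78 °C; Me2S; then TFA, CH2Cl2, 0 °C → rt; aq NaHCO3
Reagents that add atoms: none
Why: Ozonolysis with reductive work-up unmasks the methyl ketone, acidolysis of the carbamate frees the amine, and intramolecular imine condensation with the γ-ketone closes the 1-pyrroline without touching either stereocentre.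

Step 4
Reactants: 7 methyl (2S,3R)-2,3,5-trimethyl-3,4-dihydro-2H-pyrrole-3-carboxylate
Product: 8 1-(prop-2-en-1-yl) 3-methyl (2S,3R)-2,3,5-trimethyl-2,3-dihydro-1H-pyrrole-1,3-dicarboxylate
Conditions: allyl chloroformate, iPr2NEt, CH2Cl2, 0 °C → rt; then pyridinium p-toluenesulfonate (cat.), 40 °C; aq NaHCO3
Reagents that add atoms: allyl chloroformate, C=CCOC(=O)Cl
Why: N-Acylation of the cyclic ketimine gives an N-acyliminium ion that loses a proton to the enecarbamate, and mild acid equilibrates any exocyclic isomer to the more substituted endocyclic alkene.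

Step 5
Reactants: 8 1-(prop-2-en-1-yl) 3-methyl (2S,3R)-2,3,5-trimethyl-2,3-dihydro-1H-pyrrole-1,3-dicarboxylate; 9 3-methylbut-2-enoyl chloride
Product: 10 1-(prop-2-en-1-yl) 3-methyl (2S,3R)-2,3,5-trimethyl-4-(3-methylbut-2-enoyl)-2,3-dihydro-1H-pyrrole-1,3-dicarboxylate
Conditions: SnCl4, CH2Cl2, −78 → −20 °C; then Et3N; aq NaHCO3
Reagents that add atoms: none
Why: Friedel–Crafts-type β-acylation of the enecarbamate, in which the nucleophilic ring carbon C4 attacks the Lewis-acid-activated acid chloride and proton loss from the N-acyliminium ion gives the vinylogous imide; aprotic conditions should keep the alkene endocyclic so that C4 and not the methyl group reacts.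

Step 6
Reactants: 10 1-(prop-2-en-1-yl) 3-methyl (2S,3R)-2,3,5-trimethyl-4-(3-methylbut-2-enoyl)-2,3-dihydro-1H-pyrrole-1,3-dicarboxylate
Product: 11 1-(prop-2-en-1-yl) 3-methyl (2S,3R,3aS,7aS)-2,3,6,7a-tetramethyl-4-oxo-2,3,3a,4,7,7a-hexahydro-1H-indole-1,3-dicarboxylate
Conditions: Tf2NH (20 mol %), CH2Cl2, −20 → 0 °C; aq NaHCO3
Reagents that add atoms: none
Why: Intramolecular vinylogous Mannich reaction (an isomerisation), in which protonation at C4 gives a tertiary N-acyliminium ion at C5 that is attacked by the terminal carbon of the enone dienol; the six-membered ring forms on the face opposite the cis methyl groups at C2 and C3, which sets C7a, and the tether enforces the cis fusion at C3a.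

Step 7
Reactants: 11 1-(prop-2-en-1-yl) 3-methyl (2S,3R,3aS,7aS)-2,3,6,7a-tetramethyl-4-oxo-2,3,3a,4,7,7a-hexahydro-1H-indole-1,3-dicarboxylate
Product: 12 1-(prop-2-en-1-yl) 3-methyl (2S,3R,3aS,4R,7aS)-4-hydroxy-2,3,6,7a-tetramethyl-2,3,3a,4,7,7a-hexahydro-1H-indole-1,3-dicarboxylate
Conditions: NaBH4, CeCl3·7H2O, MeOH, −78 → −40 °C
Reagents that add atoms: none
Why: Luche reduction should reduce only the enone carbonyl (1,2), with hydride expected from the face of the C3a hydrogen; the configuration of this carbinol is lost again in step 11.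

Step 8
Reactants: 12 1-(prop-2-en-1-yl) 3-methyl (2S,3R,3aS,4R,7aS)-4-hydroxy-2,3,6,7a-tetramethyl-2,3,3a,4,7,7a-hexahydro-1H-indole-1,3-dicarboxylate
Product: 13 1-(prop-2-en-1-yl) 3-methyl (2S,3R,3aS,4R,7aS)-4-[(tert-butyldimethylsilyl)oxy]-2,3,6,7a-tetramethyl-2,3,3a,4,7,7a-hexahydro-1H-indole-1,3-dicarboxylate
Conditions: TBSOTf, 2,6-lutidine, CH2Cl2, −78 → 0 °C; aq NaHCO3
Reagents that add atoms: tert-butyldimethylsilyl trifluoromethanesulfonate, CC(C)(C)[Si](C)(C)OS(=O)(=O)C(F)(F)F
Why: Silyl ether formation with the silyl triflate masks the hindered allylic oxygen, so that neither lactonisation onto the neighbouring ester nor retro-Mannich chemistry is possible once the nitrogen is free.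

Step 9
Reactants: 13 1-(prop-2-en-1-yl) 3-methyl (2S,3R,3aS,4R,7aS)-4-[(tert-butyldimethylsilyl)oxy]-2,3,6,7a-tetramethyl-2,3,3a,4,7,7a-hexahydro-1H-indole-1,3-dicarboxylate
Product: 14 methyl (2S,3R,3aS,4R,7aS)-4-[(tert-butyldimethylsilyl)oxy]-2,3,6,7a-tetramethyl-2,3,3a,4,7,7a-hexahydro-1H-indole-3-carboxylate
Conditions: Pd(PPh3)4 (5 mol %), morpholine, THF, rt
Reagents that add atoms: none
Why: Tsuji–Trost deallylation, in which zerovalent palladium ionises the allyl carbamate, morpholine traps the allyl group and the carbamic acid loses CO2 to give the free secondary amine under neutral conditions.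

Step 10
Reactants: 14 methyl (2S,3R,3aS,4R,7aS)-4-[(tert-butyldimethylsilyl)oxy]-2,3,6,7a-tetramethyl-2,3,3a,4,7,7a-hexahydro-1H-indole-3-carboxylate
Product: 16 methyl (1R,2R,6R,7R,8S)-2-[(tert-butyldimethylsilyl)oxy]-4,6,7,8-tetramethylbicyclo[4.2.0]oct-3-ene-8-carboxylate, via 1,1-diazene 15 (not isolated)
Conditions: PhI(OH)OTs (2.5 equiv), NH2CO2NH4 (8 equiv), CF3CH2OH, 80 °C
Reagents that add atoms: none
Why: The iodonitrene formed from PhI(OH)OTs and ammonia aminates the hindered secondary amine, a second equivalent of oxidant takes the hydrazine to 1,1-diazene 15, and loss of N2 leaves a singlet 1,4-biradical at C2 and C7a that collapses to the C6–C7 bond. The closest known reaction is the iodonitrene-mediated contraction of polysubstituted pyrrolidines to cyclobutanes. The four-membered ring is closed by radical–radical recombination of the 1,4-biradical, the six-membered ring holding the two centres on one edge. C6 and C7 keep the configurations of C7a and C2 because the singlet pair should couple faster than rotation about C2–C3 and because C7a is locked in the ring fusion. The step needs coupling to win over β-scission of the C3–C3a bond; a silyl ether instead of a ketone at C4 removes the conjugative gain of fragmentation (which would lead on to a phenol) and the retro-Mannich channel, and the saturated C7 keeps the C7a radical from being allylic.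

Step 11
Reactants: 16 methyl (1R,2R,6R,7R,8S)-2-[(tert-butyldimethylsilyl)oxy]-4,6,7,8-tetramethylbicyclo[4.2.0]oct-3-ene-8-carboxylate
Product: 17 methyl (1R,6R,7R,8S)-4,6,7,8-tetramethyl-2-oxobicyclo[4.2.0]oct-3-ene-8-carboxylate
Conditions: DDQ, CH2Cl2/pH 7 phosphate buffer, rt
Reagents that add atoms: none
Why: Oxidative deprotection of an allylic silyl ether, in which DDQ abstracts the allylic hydride next to the silyloxy group and the silyl oxocarbenium ion loses the silyl group, so that the enone forms without a free alkoxide that could lactonise.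

Step 12
Reactants: 17 methyl (1R,6R,7R,8S)-4,6,7,8-tetramethyl-2-oxobicyclo[4.2.0]oct-3-ene-8-carboxylate
Product: 18 methyl (1R,6R,7R,8S)-4,6,7,8-tetramethyl-2-{[(trifluoromethyl)sulfonyl]oxy}bicyclo[4.2.0]octa-2,4-diene-8-carboxylate
Conditions: Tf2O, 2,6-di-tert-butyl-4-methylpyridine, CH2Cl2, 0 °C → rt; aq NaHCO3
Reagents that add atoms: trifluoromethanesulfonic anhydride, O=S(=O)(OS(=O)(=O)C(F)(F)F)C(F)(F)F
Why: Enol triflate formation, in which O-triflation of the enone and proton loss from C5 under equilibrating conditions should give the homoannular dienyl triflate, the alternative α' proton at C1 being a hindered cyclobutane methine.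

Step 13
Reactants: 18 methyl (1R,6R,7R,8S)-4,6,7,8-tetramethyl-2-{[(trifluoromethyl)sulfonyl]oxy}bicyclo[4.2.0]octa-2,4-diene-8-carboxylate
Product: 19 methyl (1R,6R,7R,8S)-2,4,6,7,8-pentamethylbicyclo[4.2.0]octa-2,4-diene-8-carboxylate
Conditions: MeMgBr, Fe(acac)3 (5 mol %), THF/NMP, −30 °C
Reagents that add atoms: methylmagnesium bromide, C[Mg]Br
Why: Iron-catalysed Kumada-type cross-coupling of the alkenyl triflate, which is much faster than attack on the hindered ester, installs the C2 methyl group.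

Step 14
Reactants: 19 methyl (1R,6R,7R,8S)-2,4,6,7,8-pentamethylbicyclo[4.2.0]octa-2,4-diene-8-carboxylate
Product: 20 [(1R,6R,7R,8S)-2,4,6,7,8-pentamethylbicyclo[4.2.0]octa-2,4-dien-8-yl]methanol
Conditions: iBu2AlH, CH2Cl2, −78 → 0 °C; aq potassium sodium tartrate
Reagents that add atoms: none
Why: Hydride reduction of the neopentyl ester to the primary alcohol, to which the diene is inert.

Step 15
Reactants: 20 [(1R,6R,7R,8S)-2,4,6,7,8-pentamethylbicyclo[4.2.0]octa-2,4-dien-8-yl]methanol
Product: 21 (1R,6R,7R,8S)-2,4,6,7,8-pentamethylbicyclo[4.2.0]octa-2,4-diene-8-carbaldehyde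
Conditions: Dess–Martin periodinane, NaHCO3, CH2Cl2, 0 °C → rt
Reagents that add atoms: none
Why: Buffered Dess–Martin oxidation should give the non-enolisable aldehyde without touching the diene.

Step 16
Reactants: 21 (1R,6R,7R,8S)-2,4,6,7,8-pentamethylbicyclo[4.2.0]octa-2,4-diene-8-carbaldehyde; 22 methyl 2-methyl-3-oxopentanoate
Product: 23 methyl 5-hydroxy-2,4-dimethyl-3-oxo-5-[(1R,6R,7R,8S)-2,4,6,7,8-pentamethylbicyclo[4.2.0]octa-2,4-dien-8-yl]pentanoate (C2/C4/C5 diastereomer mixture)
Conditions: 22, NaH, then n-BuLi, THF, 0 °C; then 21, −78 °C; aq NH4Cl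
Reagents that add atoms: none
Why: Aldol addition of the β-keto ester dianion through its more nucleophilic γ-carbon to the non-enolisable aldehyde; the new stereocentres are removed in the next two steps.

Step 17
Reactants: 23 methyl 5-hydroxy-2,4-dimethyl-3-oxo-5-[(1R,6R,7R,8S)-2,4,6,7,8-pentamethylbicyclo[4.2.0]octa-2,4-dien-8-yl]pentanoate
Product: 24 methyl 2,4-dimethyl-3,5-dioxo-5-[(1R,6R,7R,8S)-2,4,6,7,8-pentamethylbicyclo[4.2.0]octa-2,4-dien-8-yl]pentanoate
Conditions: Dess–Martin periodinane, NaHCO3, CH2Cl2, rt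
Reagents that add atoms: none
Why: Dess–Martin oxidation of the β-hydroxy ketone gives the β,δ-diketo ester, present as its enol forms.

Step 18
Reactants: 24 methyl 2,4-dimethyl-3,5-dioxo-5-[(1R,6R,7R,8S)-2,4,6,7,8-pentamethylbicyclo[4.2.0]octa-2,4-dien-8-yl]pentanoate
Product: 25 4-hydroxy-3,5-dimethyl-6-[(1R,6R,7R,8S)-2,4,6,7,8-pentamethylbicyclo[4.2.0]octa-2,4-dien-8-yl]-2H-pyran-2-one
Conditions: DBU, toluene, 60 °C
Reagents that add atoms: none
Why: Base-mediated lactonisation, in which the enol oxygen of the δ-ketone attacks the ester and methanol is lost, gives the 4-hydroxy-2-pyranone.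

Step 19
Reactants: 25 4-hydroxy-3,5-dimethyl-6-[(1R,6R,7R,8S)-2,4,6,7,8-pentamethylbicyclo[4.2.0]octa-2,4-dien-8-yl]-2H-pyran-2-one
Product: 26 2-methoxy-3,5-dimethyl-6-[(1R,6R,7R,8S)-2,4,6,7,8-pentamethylbicyclo[4.2.0]octa-2,4-dien-8-yl]-4H-pyran-4-one
Conditions: MeOTf, 2,6-di-tert-butyl-4-methylpyridine, CH2Cl2, 0 °C → rt; aq NaHCO3
Reagents that add atoms: methyl trifluoromethanesulfonate, COS(=O)(=O)C(F)(F)F
Why: O-Methylation of the neutral hydroxypyranone at its lactone carbonyl oxygen, the most nucleophilic site, followed by proton loss gives the 2-methoxy-4-pyranone, the hindered pyridine only scavenging the acid so that the diene is spared.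

Step 20
Reactants: 26 2-methoxy-3,5-dimethyl-6-[(1R,6R,7R,8S)-2,4,6,7,8-pentamethylbicyclo[4.2.0]octa-2,4-dien-8-yl]-4H-pyran-4-one
Product: 27 2-methoxy-3,5-dimethyl-6-[(1R,2S,5R,6R,7R,8S)-2,5-epidioxy-2,4,6,7,8-pentamethylbicyclo[4.2.0]oct-3-en-8-yl]-4H-pyran-4-one (CNP0183511.1)
Conditions: O2, methylene blue, visible light, CH2Cl2, 0 °C
Reagents that add atoms: dioxygen, O=O
Why: Singlet-oxygen [4+2] cycloaddition to the cyclohexadiene from the face anti to the cyclobutane, whose endo pyranone shields the syn face, sets the two peroxide carbons C2 and C5.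

Compound list
1 | methyl (3S)-3-[(tert-butoxycarbonyl)amino]butanoate | C[C@H](NC(=O)OC(C)(C)C)CC(=O)OC | starting material
2 | 3-bromo-2-methylprop-1-ene | CC(=C)CBr | starting material
3 | methyl (2S,3S)-3-[(tert-butoxycarbonyl)amino]-2-(2-methylprop-2-en-1-yl)butanoate | COC(=O)[C@@H](CC(C)=C)[C@H](C)NC(=O)OC(C)(C)C | intermediate
4 | methyl (2R,3S)-3-[(tert-butoxycarbonyl)amino]-2-methyl-2-(2-methylprop-2-en-1-yl)butanoate | COC(=O)[C@@](CC(C)=C)(C)[C@H](C)NC(=O)OC(C)(C)C | intermediate
5 | methyl (2R,3S)-3-[(tert-butoxycarbonyl)amino]-2-methyl-2-(2-oxopropyl)butanoate (keto carbamate, not isolated) | COC(=O)[C@@](CC(C)=O)(C)[C@H](C)NC(=O)OC(C)(C)C | intermediate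
6 | methyl (2R,3S)-3-amino-2-methyl-2-(2-oxopropyl)butanoate (amino ketone, not isolated) | COC(=O)[C@@](CC(C)=O)(C)[C@H](C)N | intermediate
7 | methyl (2S,3R)-2,3,5-trimethyl-3,4-dihydro-2H-pyrrole-3-carboxylate | COC(=O)[C@@]1(C)[C@H](C)N=C(C)C1 | intermediate
8 | 1-(prop-2-en-1-yl) 3-methyl (2S,3R)-2,3,5-trimethyl-2,3-dihydro-1H-pyrrole-1,3-dicarboxylate | COC(=O)[C@@]1(C)[C@H](C)N(C(=O)OCC=C)C(C)=C1 | intermediate
9 | 3-methylbut-2-enoyl chloride | CC(C)=CC(=O)Cl | starting material
10 | 1-(prop-2-en-1-yl) 3-methyl (2S,3R)-2,3,5-trimethyl-4-(3-methylbut-2-enoyl)-2,3-dihydro-1H-pyrrole-1,3-dicarboxylate | COC(=O)[C@@]1(C)[C@H](C)N(C(=O)OCC=C)C(C)=C1C(=O)C=C(C)C | intermediate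
11 | 1-(prop-2-en-1-yl) 3-methyl (2S,3R,3aS,7aS)-2,3,6,7a-tetramethyl-4-oxo-2,3,3a,4,7,7a-hexahydro-1H-indole-1,3-dicarboxylate | COC(=O)[C@@]1(C)[C@H](C)N(C(=O)OCC=C)[C@@]2(C)CC(C)=CC(=O)[C@@H]12 | intermediate
12 | 1-(prop-2-en-1-yl) 3-methyl (2S,3R,3aS,4R,7aS)-4-hydroxy-2,3,6,7a-tetramethyl-2,3,3a,4,7,7a-hexahydro-1H-indole-1,3-dicarboxylate | COC(=O)[C@@]1(C)[C@H](C)N(C(=O)OCC=C)[C@@]2(C)CC(C)=C[C@@H](O)[C@@H]12 | intermediate
13 | 1-(prop-2-en-1-yl) 3-methyl (2S,3R,3aS,4R,7aS)-4-[(tert-butyldimethylsilyl)oxy]-2,3,6,7a-tetramethyl-2,3,3a,4,7,7a-hexahydro-1H-indole-1,3-dicarboxylate | COC(=O)[C@@]1(C)[C@H](C)N(C(=O)OCC=C)[C@@]2(C)CC(C)=C[C@@H](O[Si](C)(C)C(C)(C)C)[C@@H]12 | intermediate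
14 | methyl (2S,3R,3aS,4R,7aS)-4-[(tert-butyldimethylsilyl)oxy]-2,3,6,7a-tetramethyl-2,3,3a,4,7,7a-hexahydro-1H-indole-3-carboxylate (substrate of the key step) | COC(=O)[C@@]1(C)[C@H](C)N[C@@]2(C)CC(C)=C[C@@H](O[Si](C)(C)C(C)(C)C)[C@@H]12 | intermediate
15 | 1,1-diazene (N-nitrene) of 14 (not isolated) | COC(=O)[C@@]1(C)[C@H](C)[N+](=[N-])[C@@]2(C)CC(C)=C[C@@H](O[Si](C)(C)C(C)(C)C)[C@@H]12 | intermediate
16 | methyl (1R,2R,6R,7R,8S)-2-[(tert-butyldimethylsilyl)oxy]-4,6,7,8-tetramethylbicyclo[4.2.0]oct-3-ene-8-carboxylate | COC(=O)[C@@]1(C)[C@H](C)[C@@]2(C)CC(C)=C[C@@H](O[Si](C)(C)C(C)(C)C)[C@@H]12 | intermediate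
17 | methyl (1R,6R,7R,8S)-4,6,7,8-tetramethyl-2-oxobicyclo[4.2.0]oct-3-ene-8-carboxylate | COC(=O)[C@@]1(C)[C@H](C)[C@@]2(C)CC(C)=CC(=O)[C@@H]12 | intermediate
18 | methyl (1R,6R,7R,8S)-4,6,7,8-tetramethyl-2-{[(trifluoromethyl)sulfonyl]oxy}bicyclo[4.2.0]octa-2,4-diene-8-carboxylate | COC(=O)[C@@]1(C)[C@H](C)[C@@]2(C)C=C(C)C=C(OS(=O)(=O)C(F)(F)F)[C@@H]12 | intermediate
19 | methyl (1R,6R,7R,8S)-2,4,6,7,8-pentamethylbicyclo[4.2.0]octa-2,4-diene-8-carboxylate | COC(=O)[C@@]1(C)[C@H](C)[C@@]2(C)C=C(C)C=C(C)[C@@H]12 | intermediate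
20 | [(1R,6R,7R,8S)-2,4,6,7,8-pentamethylbicyclo[4.2.0]octa-2,4-dien-8-yl]methanol | OC[C@@]1(C)[C@H](C)[C@@]2(C)C=C(C)C=C(C)[C@@H]12 | intermediate
21 | (1R,6R,7R,8S)-2,4,6,7,8-pentamethylbicyclo[4.2.0]octa-2,4-diene-8-carbaldehyde | O=C[C@@]1(C)[C@H](C)[C@@]2(C)C=C(C)C=C(C)[C@@H]12 | intermediate
22 | methyl 2-methyl-3-oxopentanoate (racemic) | CCC(=O)C(C)C(=O)OC | starting material
23 | methyl 5-hydroxy-2,4-dimethyl-3-oxo-5-[(1R,6R,7R,8S)-2,4,6,7,8-pentamethylbicyclo[4.2.0]octa-2,4-dien-8-yl]pentanoate (diastereomer mixture in the chain) | COC(=O)C(C)C(=O)C(C)C(O)[C@@]1(C)[C@H](C)[C@@]2(C)C=C(C)C=C(C)[C@@H]12 | intermediate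
24 | methyl 2,4-dimethyl-3,5-dioxo-5-[(1R,6R,7R,8S)-2,4,6,7,8-pentamethylbicyclo[4.2.0]octa-2,4-dien-8-yl]pentanoate | COC(=O)C(C)C(=O)C(C)C(=O)[C@@]1(C)[C@H](C)[C@@]2(C)C=C(C)C=C(C)[C@@H]12 | intermediate
25 | 4-hydroxy-3,5-dimethyl-6-[(1R,6R,7R,8S)-2,4,6,7,8-pentamethylbicyclo[4.2.0]octa-2,4-dien-8-yl]-2H-pyran-2-one | CC3=C(O)C(C)=C(OC3=O)[C@@]1(C)[C@H](C)[C@@]2(C)C=C(C)C=C(C)[C@@H]12 | intermediate
26 | 2-methoxy-3,5-dimethyl-6-[(1R,6R,7R,8S)-2,4,6,7,8-pentamethylbicyclo[4.2.0]octa-2,4-dien-8-yl]-4H-pyran-4-one | COc1oc([C@@]2(C)[C@H](C)[C@@]3(C)C=C(C)C=C(C)[C@@H]23)c(C)c(=O)c1C | intermediate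
27 | 2-methoxy-3,5-dimethyl-6-[(1R,2S,5R,6R,7R,8S)-2,5-epidioxy-2,4,6,7,8-pentamethylbicyclo[4.2.0]oct-3-en-8-yl]-4H-pyran-4-one (CNP0183511.1; peroxide bridge anti to the cyclobutane) | COc1oc([C@@]2(C)[C@H](C)[C@@]3(C)[C@@H]4OO[C@@](C)(C=C4C)[C@@H]23)c(C)c(=O)c1C | target

Total step count: 20. Longest linear sequence: 20 steps (from 1; the route is fully linear).

Steps most likely to fail

Step 10. The N-amination of the hindered amine may be slow, or the 1,4-biradical may fragment by β-scission into methyl tiglate and a cyclohexadiene at 80 °C instead of coupling. The fallback sets out from 14 and returns at 16. N-Nitrosation with tert-butyl nitrite in CH2Cl2 should give the N-nitrosamine F1. Reduction with Zn in AcOH/MeOH at 0 °C should give the N-aminopyrrolidine F2. Oxidation of this hydrazine with HgO in CH2Cl2 at 0 °C generates the same 1,1-diazene 15 from an isolated precursor and at a temperature at which radical coupling is favoured over fragmentation; loss of N2 then gives 16.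

Step 6. C-Protonation of the vinylogous imide may be inefficient, or the acid may expel the carbamate from the product and drive aromatisation. The fallback sets out from 10 and returns at 11, and it is neutral until the last operation. Soft enolisation with TBSOTf and Et3N in CH2Cl2 gives the silyl trienol ether F3. Heating in toluene should bring about a thermal 6π-electrocyclisation of the isomer that has the ring carbon cis to the isopropenyl group, giving the bicyclic silyl dienol ether F4 with the new bond again formed anti to the C2 and C3 methyl groups. Buffered HF·pyridine in THF then releases the cis-fused enone 11.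

Step 5. Acylation may occur at the exocyclic methyl carbon after migration of the alkene, or not at all at the hindered ring carbon. The fallback sets out from 8 and returns at 10, and it builds the side chain in two stages with a smaller electrophile. Vilsmeier–Haack formylation (POCl3, DMF, 0 °C; aq NaOAc) gives the aldehyde F5. Addition of 2-methylprop-1-enylmagnesium bromide in THF at −78 °C gives the dienyl carbinol F6. Oxidation with MnO2 in CH2Cl2 gives 10.

Further compounds
F1 | step 10 | methyl (2S,3R,3aS,4R,7aS)-4-[(tert-butyldimethylsilyl)oxy]-2,3,6,7a-tetramethyl-1-nitroso-2,3,3a,4,7,7a-hexahydro-1H-indole-3-carboxylate | COC(=O)[C@@]1(C)[C@H](C)N(N=O)[C@@]2(C)CC(C)=C[C@@H](O[Si](C)(C)C(C)(C)C)[C@@H]12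
F2 | step 10 | methyl (2S,3R,3aS,4R,7aS)-1-amino-4-[(tert-butyldimethylsilyl)oxy]-2,3,6,7a-tetramethyl-2,3,3a,4,7,7a-hexahydro-1H-indole-3-carboxylate | COC(=O)[C@@]1(C)[C@H](C)N(N)[C@@]2(C)CC(C)=C[C@@H](O[Si](C)(C)C(C)(C)C)[C@@H]12
F3 | step 6 | 1-(prop-2-en-1-yl) 3-methyl (2S,3R)-4-{1-[(tert-butyldimethylsilyl)oxy]-3-methylbuta-1,3-dien-1-yl}-2,3,5-trimethyl-2,3-dihydro-1H-pyrrole-1,3-dicarboxylate | COC(=O)[C@@]1(C)[C@H](C)N(C(=O)OCC=C)C(C)=C1C(O[Si](C)(C)C(C)(C)C)=CC(C)=C
F4 | step 6 | 1-(prop-2-en-1-yl) 3-methyl (2S,3R,7aS)-4-[(tert-butyldimethylsilyl)oxy]-2,3,6,7a-tetramethyl-2,3,7,7a-tetrahydro-1H-indole-1,3-dicarboxylate | COC(=O)[C@@]1(C)[C@H](C)N(C(=O)OCC=C)[C@@]2(C)CC(C)=CC(O[Si](C)(C)C(C)(C)C)=C12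
F5 | step 5 | 1-(prop-2-en-1-yl) 3-methyl (2S,3R)-4-formyl-2,3,5-trimethyl-2,3-dihydro-1H-pyrrole-1,3-dicarboxylate | COC(=O)[C@@]1(C)[C@H](C)N(C(=O)OCC=C)C(C)=C1C=O
F6 | step 5 | 1-(prop-2-en-1-yl) 3-methyl (2S,3R)-4-(1-hydroxy-3-methylbut-2-en-1-yl)-2,3,5-trimethyl-2,3-dihydro-1H-pyrrole-1,3-dicarboxylate (carbinol epimers) | COC(=O)[C@@]1(C)[C@H](C)N(C(=O)OCC=C)C(C)=C1C(O)C=C(C)C
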